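## Retrosynthetic overview

Atoms carry prostanoid labels: C1 ester carbon, C9 ketone, C10 (Cl), C11, C12 (acetoxy carbon), C13–C20 octenyl chain.

1. C7=C8 and the C12 acetate come last: aldol addition of a 2-chloro-4-silyloxy-cyclopentenone to methyl (E)-7-oxohept-5-enoate, then acetylation and β-elimination.
2. The (Z)-C14=C15 alkene comes from a Z-selective Wittig reaction on a CH2CHO arm at C12.
3. Key disconnection C9–C10: an aldehyde carbon is delivered as an acyl anion equivalent (acyl–rhodium hydride) to the chloroalkyne of a prochiral dialdehyde. C9 and C10 are both acceptor carbons (C10 is β to the C12 oxygen), so the 1,4-pattern C9=O / C12–O needs this polarity reversal.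
4. The same step closes the only ring (the cyclopentenone), fixes C12 by choosing between two enantiotopic CH2CHO arms, and brings in C10–Cl.
5. The dialdehyde comes from ozonolysis of a diallyl(chloroethynyl)carbinol silyl ether, made from diallyl ketone and lithium chloroacetylide.

Assumption: the sense of induction of the chiral ligand on this new substrate class is unknown; both mirror images of i-Pr-DuPHOS are commercial, and the first run shows which one gives the cyclised keto-aldehyde as drawn.

## Route

Step 1
Reactants: 1 hepta-1,6-dien-4-ol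
Product: 2 hepta-1,6-dien-4-one
Conditions: Dess–Martin periodinane, CH2Cl2, 0 °C → rt; used at once
Reagents that add atoms: none
Why: Dess–Martin oxidation of a secondary alcohol under neutral conditions, which spares the two β,γ-alkenes from migration into conjugation; no stereocentre is formed.

Step 2
Reactants: 2 hepta-1,6-dien-4-one; 3 cis-1,2-dichloroethene
Product: 5 {[4-(chloroethynyl)hepta-1,6-dien-4-yl]oxy}(trimethyl)silane, via lithium alkoxide 4 (not isolated)
Conditions: 3, MeLi (2 equiv), Et2O, 0 °C → rt; CeCl3, THF, −78 °C; 2, −78 °C; then Me3SiCl, −78 °C → rt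
Reagents that add atoms: chlorotrimethylsilane, C[Si](C)(C)Cl
Why: 1,2-addition of an alkynyl nucleophile to a ketone, the cerium-modified chloroacetylide being too weakly basic to enolise the doubly allylic ketone, followed by O-silylation of the tertiary alkoxide in the same flask; the new quaternary carbon (future C12) bears two identical allyl groups and is not yet a stereocentre.

Step 3
Reactants: 5 {[4-(chloroethynyl)hepta-1,6-dien-4-yl]oxy}(trimethyl)silane
Product: 7 3-(chloroethynyl)-3-[(trimethylsilyl)oxy]pentanedial, via bis-ozonide 6 (not isolated)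
Conditions: O3, CH2Cl2, −78 °C (stopped at first excess of ozone); then PPh3, −78 °C → rt; used crude
Reagents that add atoms: ozone, [O-][O+]=O
Why: ozonolysis with reductive work-up, in which the two terminal alkenes are cleaved far faster than the electron-poor chloroalkyne and the tertiary silyl ether is inert; the carbinol carbon stays prochiral (two identical CH2CHO arms).

Step 4
Reactants: 7 3-(chloroethynyl)-3-[(trimethylsilyl)oxy]pentanedial
Product: 8 2-[(1S)-3-chloro-4-oxo-1-[(trimethylsilyl)oxy]cyclopent-2-en-1-yl]acetaldehyde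
Conditions: [Rh(nbd)2]BF4 (5 mol%), enantiopure i-Pr-DuPHOS (6 mol%, whichever antipode gives (S)-8), H2 pre-activation then Ar, CH2Cl2, rt
Reagents that add atoms: none
Why: Proposed new method: oxidative addition of monovalent rhodium into one aldehyde C–H bond gives an acyl–rhodium hydride (an acyl anion equivalent) that adds trans across the chloroalkyne, hydride to C11 and rhodium to the chlorine-bearing C10 as the six-membered rhodacycle requires, and C9–C10 reductive elimination gives the 2-chloroenone, the chiral bisphosphine choosing between the two enantiotopic CH2CHO arms and so fixing C12; the closest known reaction type is the rhodium-catalysed intramolecular trans-hydroacylation of 4-alkynals to cyclopentenones, including its enantioselective desymmetrisation of 3-alkoxy-3,3-dialkynyl aldehydes and kinetic resolution of 3-alkoxy-4-alkynals with this ligand class, and rhodium-catalysed Pauson–Khand reactions of chloro-enynes show that 1-chloroalkynes survive such catalysts and emerge as α-chloroenones.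

Step 5
Reactants: 8 2-[(1S)-3-chloro-4-oxo-1-[(trimethylsilyl)oxy]cyclopent-2-en-1-yl]acetaldehyde; 9 hexyltriphenylphosphonium bromide
Product: 10 (4S)-2-chloro-4-[(2Z)-oct-2-en-1-yl]-4-[(trimethylsilyl)oxy]cyclopent-2-en-1-one
Conditions: 9, NaN(SiMe3)2 (1.05 equiv), THF, −78 °C; then 8, −78 → −20 °C
Reagents that add atoms: none
Why: Wittig olefination with a salt-free unstabilised ylide, which attacks the aldehyde at −78 °C far faster than the hindered enone and gives the Z-alkene under kinetic control through the cis-oxaphosphetane; C12 is not touched.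

Step 6
Reactants: 11 methyl hex-5-enoate; 12 (E)-but-2-enal
Product: 13 methyl (5E)-7-oxohept-5-enoate
Conditions: second-generation Hoveyda–Grubbs catalyst RuCl2(H2IMes)(=CH-C6H4-2-O-i-Pr) (2 mol%), 12 (4 equiv), CH2Cl2, 40 °C
Reagents that add atoms: none
Why: olefin cross-metathesis of a terminal alkene with an excess of an enal partner, E-selective under thermodynamic control and driven by loss of propene; no stereocentre.

Step 7
Reactants: 10 (4S)-2-chloro-4-[(2Z)-oct-2-en-1-yl]-4-[(trimethylsilyl)oxy]cyclopent-2-en-1-one; 13 methyl (5E)-7-oxohept-5-enoate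
Product: 16 methyl (5E)-7-[(5S)-3-chloro-5-hydroxy-5-[(2Z)-oct-2-en-1-yl]-2-oxocyclopent-3-en-1-yl]-7-hydroxyhept-5-enoate, via lithium dienolate 14 (not isolated), via silyl ether aldol 15 (not isolated)
Conditions: LiN(i-Pr)2 (1.1 equiv), THF, −78 °C; 13, −78 °C; then 1 M HCl, THF, 0 °C
Reagents that add atoms: none
Why: kinetic lithium enolate aldol addition at C8, the only enolisable position (C10 bears chlorine, C12 is quaternary), with 1,2-attack on the enal as in classical alkylidene-cyclopentenone prostanoid syntheses, after which mild acid hydrolyses the labile tertiary trimethylsilyl ether; the new C7 and C8 centres form as mixtures that are erased in step 8, and C12 is untouched.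

Step 8
Reactants: 16 methyl (5E)-7-[(5S)-3-chloro-5-hydroxy-5-[(2Z)-oct-2-en-1-yl]-2-oxocyclopent-3-en-1-yl]-7-hydroxyhept-5-enoate
Product: 18 methyl (5E,7E)-7-[(5R)-5-acetoxy-3-chloro-5-[(2Z)-oct-2-en-1-yl]-2-oxocyclopent-3-en-1-ylidene]hept-5-enoate, via bis-acetate 17 (not isolated)
Conditions: Ac2O (5 equiv), Et3N, DMAP, CH2Cl2, rt, 24 h; then DBU, 0 °C → rt; 7E isomer separated from minor 7Z by chromatography
Reagents that add atoms: acetic anhydride, CC(=O)OC(C)=O
Why: DMAP-catalysed acetylation of both hydroxyls followed by E1cB elimination of the C7 acetate (loss of the C12 acetate would give an antiaromatic cyclopentadienone and does not compete) gives the more stable 7E dienone without touching the C12–O bond, so C12 keeps its configuration and its label changes from S to R only because C8 becomes sp2.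

## Compound list

1 | hepta-1,6-dien-4-ol | C=CCC(O)CC=C | starting material
2 | hepta-1,6-dien-4-one | C=CCC(=O)CC=C | intermediate
3 | cis-1,2-dichloroethene | Cl/C=C\Cl | starting material
4 | lithium 4-(chloroethynyl)hepta-1,6-dien-4-olate (tertiary alkoxide, written as its lithium salt) | [Li+].[O-]C(CC=C)(CC=C)C#CCl | intermediate
5 | {[4-(chloroethynyl)hepta-1,6-dien-4-yl]oxy}(trimethyl)silane | C=CCC(CC=C)(O[Si](C)(C)C)C#CCl | intermediate
6 | bis-ozonide of 5: both allyl termini as 1,2,4-trioxolan-3-ylmethyl groups (diastereomer mixture) | ClC#CC(O[Si](C)(C)C)(CC1OCOO1)CC1OCOO1 | intermediate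
7 | 3-(chloroethynyl)-3-[(trimethylsilyl)oxy]pentanedial (prochiral) | O=CCC(O[Si](C)(C)C)(CC=O)C#CCl | intermediate
8 | 2-[(1S)-3-chloro-4-oxo-1-[(trimethylsilyl)oxy]cyclopent-2-en-1-yl]acetaldehyde (C12 spatially as in the target) | O=CC[C@@]1(O[Si](C)(C)C)C=C(Cl)C(=O)C1 | intermediate
9 | hexyltriphenylphosphonium bromide | CCCCCC[P+](c1ccccc1)(c1ccccc1)c1ccccc1.[Br-] | starting material
10 | (4S)-2-chloro-4-[(2Z)-oct-2-en-1-yl]-4-[(trimethylsilyl)oxy]cyclopent-2-en-1-one | CCCCC/C=C\C[C@@]1(O[Si](C)(C)C)C=C(Cl)C(=O)C1 | intermediate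
11 | methyl hex-5-enoate | C=CCCCC(=O)OC | starting material
12 | (E)-but-2-enal (crotonaldehyde) | C/C=C/C=O | starting material
13 | methyl (5E)-7-oxohept-5-enoate | COC(=O)CCC/C=C/C=O | intermediate
14 | lithium (3S)-5-chloro-3-[(2Z)-oct-2-en-1-yl]-3-[(trimethylsilyl)oxy]cyclopenta-1,4-dien-1-olate (C9–O–Li, C8=C9) | CCCCC/C=C\C[C@@]1(O[Si](C)(C)C)C=C(Cl)C(O[Li])=C1 | intermediate
15 | methyl (5E)-7-[(5S)-3-chloro-5-[(2Z)-oct-2-en-1-yl]-2-oxo-5-[(trimethylsilyl)oxy]cyclopent-3-en-1-yl]-7-hydroxyhept-5-enoate (epimer mixture at C7 and C8) | CCCCC/C=C\C[C@@]1(O[Si](C)(C)C)C=C(Cl)C(=O)C1C(O)/C=C/CCCC(=O)OC | intermediate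
16 | methyl (5E)-7-[(5S)-3-chloro-5-hydroxy-5-[(2Z)-oct-2-en-1-yl]-2-oxocyclopent-3-en-1-yl]-7-hydroxyhept-5-enoate (epimer mixture at C7 and C8) | CCCCC/C=C\C[C@@]1(O)C=C(Cl)C(=O)C1C(O)/C=C/CCCC(=O)OC | intermediate
17 | methyl (5E)-7-acetoxy-7-[(5S)-5-acetoxy-3-chloro-5-[(2Z)-oct-2-en-1-yl]-2-oxocyclopent-3-en-1-yl]hept-5-enoate (epimer mixture at C7 and C8) | CCCCC/C=C\C[C@@]1(OC(C)=O)C=C(Cl)C(=O)C1C(OC(C)=O)/C=C/CCCC(=O)OC | intermediate
18 | methyl (5E,7E)-7-[(5R)-5-acetoxy-3-chloro-5-[(2Z)-oct-2-en-1-yl]-2-oxocyclopent-3-en-1-ylidene]hept-5-enoate (12R, 5E, 7E, 14Z) | CCCCC/C=C\C[C@@]1(OC(C)=O)C=C(Cl)C(=O)/C1=C/C=C/CCCC(=O)OC | target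

## Step count and risks

Total: 8 steps. Longest linear sequence: 7 steps (steps 1, 2, 3, 4, 5, 7, 8, from 1); step 6 is the one-step side branch.

Most likely to fail:

- **Step 4.** The desymmetrising hydroacylation is new: enantioselectivity between the two aldehyde arms is untested, and cis-hydroacylation to a cyclobutanone or interference by the chloroalkyne may compete. The fallback gives up desymmetrisation for kinetic resolution, with ring closure placed after the olefination. It sets out from 7: one equivalent of the ylide made from 9 (NaN(SiMe3)2, THF, −78 °C) olefinates one arm statistically to racemic (5Z)-3-(chloroethynyl)-3-[(trimethylsilyl)oxy]undec-5-enal F1. F1 is then cyclised with the [Rh(nbd)2]BF4/i-Pr-DuPHOS catalyst (of the appropriate handedness for 10) to about half conversion, the documented kinetic-resolution mode for 3-alkoxy-4-alkynals. The fast enantiomer gives 10 directly, where the route is rejoined (8 is bypassed).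

- **Step 5.** The basic ylide may attack or enolise the α-chloroenone instead of the aldehyde. The fallback builds the Z-alkene by metathesis without any ylide. It sets out from 8: methylenation of the aldehyde with the Takai–Lombardo reagent (Zn, CH2Br2, TiCl4, THF, 0 °C) gives (4S)-2-chloro-4-(prop-2-en-1-yl)-4-[(trimethylsilyl)oxy]cyclopent-2-en-1-one F2. Z-selective cross-metathesis of F2 with excess hept-1-ene, using the cyclometalated ruthenium nitrato catalyst C32H41N3O4Ru (chelating adamantyl-mesityl imidazolinylidene, nitrate, 2-isopropoxybenzylidene), then gives 10, where the route is rejoined.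

- **Step 2.** Ketone 2 may enolise or isomerise to the conjugated dienone before the acetylide adds. The fallback makes the carbinol from an ester and never passes through 2. It sets out from 3: lithium chloroacetylide, made as in step 2, is added to ethyl chloroformate at −78 °C to give ethyl 3-chloroprop-2-ynoate F3. CH2=CHCH2MgBr (2.2 equiv, THF, −78 °C) adds twice, through the transient 1-chlorohex-5-en-1-yn-3-one F4, to give 4-(chloroethynyl)hepta-1,6-dien-4-ol F5 after NH4Cl work-up. N-(Trimethylsilyl)imidazole then silylates F5 to 5, where the route is rejoined (1 and 2 are not needed).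

## Further compounds

F1 | step 4 | rac-(5Z)-3-(chloroethynyl)-3-[(trimethylsilyl)oxy]undec-5-enal | CCCCC/C=C\CC(O[Si](C)(C)C)(CC=O)C#CCl
F2 | step 5 | (4S)-2-chloro-4-(prop-2-en-1-yl)-4-[(trimethylsilyl)oxy]cyclopent-2-en-1-one | C=CC[C@@]1(O[Si](C)(C)C)C=C(Cl)C(=O)C1
F3 | step 2 | ethyl 3-chloroprop-2-ynoate | CCOC(=O)C#CCl
F4 | step 2 | 1-chlorohex-5-en-1-yn-3-one | C=CCC(=O)C#CCl
F5 | step 2 | 4-(chloroethynyl)hepta-1,6-dien-4-ol | C=CCC(O)(CC=C)C#CCl
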